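**Retrosynthetic overview** (ring A = benzo ring of the chroman, ring B = benzo ring of the benzofuran)
- Furan ring, closed last: the benzofuran O1–C2 bond comes from cyclodehydration of a ring A–CO–CH2–ring B ketone, itself made by Pd α-arylation of an 8-acetylflavan with a ring B aryl bromide.
- Pyran ring, closed first: the flavan O1–C2 bond and the only stereocentre come from an enantioselective intramolecular hydroaryloxylation of an ortho-cinnamylphenol.
- Ring A is bought as symmetric 2,6-dihydroxy-4-methoxyacetophenone; its acetyl group fixes the ring A regiochemistry and later becomes C2 and C3 of the benzofuran.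
- Ring B bromide: 3-methoxy-2-methylphenol, then C–H borylation/oxidation (third oxygen), bis-silylation and sterically controlled bromination.

Assumption: 1, 2 and 6 are catalogue compounds, and the enantiomer of the cobalt salen complex that gives the (S)-flavan is chosen by trial.

**Step 1**
Reactants: 1 1-(2,6-dihydroxy-4-methoxyphenyl)ethanone; 2 (E)-3-phenylprop-2-en-1-ol (cinnamyl alcohol)
Product: 3 1-{2,6-dihydroxy-4-methoxy-3-[(2E)-3-phenylprop-2-en-1-yl]phenyl}ethanone
Conditions: Pd(PPh3)4 (5 mol%), Et3B (0.5 equiv), THF, 50 °C (1 in 1.3-fold excess)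
Reagents that add atoms: none
Why: Tsuji–Trost-type C-allylation in which Et3B activates the allylic alcohol for ionisation by zerovalent palladium and the phenol carbon attacks the unsubstituted allyl terminus to give the linear E-cinnamyl group; C3 and C5 of 1 are equivalent, so only one mono-adduct exists, and the neutral medium avoids acid-induced racemic ring closure.

**Step 2**
Reactants: 3 1-{2,6-dihydroxy-4-methoxy-3-[(2E)-3-phenylprop-2-en-1-yl]phenyl}ethanone
Product: 4 1-[(2S)-7-hydroxy-5-methoxy-2-phenyl-3,4-dihydro-2H-chromen-8-yl]ethanone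
Conditions: [N,N'-bis(3,5-di-tert-butylsalicylidene)-trans-cyclohexane-1,2-diaminato]cobalt (5 mol%, the antipode that furnishes (S)-4), N-fluoro-2,4,6-trimethylpyridinium tetrafluoroborate (1.5 equiv), PhSiH3 (1.2 equiv), PhCF3/acetone, −10 °C
Reagents that add atoms: none
Why: Proposed new method: enantioselective 6-endo hydroaryloxylation of an internal styrene by metal-hydride hydrogen-atom transfer and radical-polar crossover, in which a trivalent cobalt hydride (from the divalent cobalt salen complex, the N–F oxidant and PhSiH3) gives H• to the alkene carbon next to the ring A CH2, the benzylic radical is captured and oxidised to a chiral tetravalent benzylcobalt species, and the ortho phenol (collidine as base) displaces cobalt with inversion, the salen ligand selecting between the equilibrating diastereomeric alkylcobalt species so that the 2S centre is set in the C–O bond-forming event; closest known reaction type is cobalt salen-catalysed Mukaiyama-type intramolecular hydroalkoxylation of unactivated alkenols (racemic, and enantioselective for aliphatic alcohols), not shown for a chelated phenol adding to a β-alkylstyrene to give a 2-arylchroman, and the neutral conditions tolerate the basic aryl ketone that would bind a strong chiral acid.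

**Step 3**
Reactants: 4 1-[(2S)-7-hydroxy-5-methoxy-2-phenyl-3,4-dihydro-2H-chromen-8-yl]ethanone
Product: 5 1-[(2S)-5-methoxy-7-(methoxymethoxy)-2-phenyl-3,4-dihydro-2H-chromen-8-yl]ethanone
Conditions: NaH, MOMCl, THF/DMF, 0 °C to rt
Reagents that add atoms: chloro(methoxy)methane (MOMCl), COCCl
Why: Williamson-type MOM ether formation on the single, chelated phenol so that only the acetyl CH3 is acidic in the coupling step; the stereocentre has no acidic hydrogen.

**Step 4**
Reactants: 6 3-methoxy-2-methylphenol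
Product: 9 5-methoxy-4-methylbenzene-1,3-diol, via O-boryl ether 7 (not isolated), via C-borylated boronate 8 (not isolated)
Conditions: HBpin (2.5 equiv), [Ir(OMe)(cod)]2 (1.5 mol%), dtbpy (3 mol%), THF, 80 °C; then aq. KHSO5 (as 2KHSO5·KHSO4·K2SO4), acetone, 0 °C to rt
Reagents that add atoms: pinacolborane, [H]B1OC(C)(C)C(C)(C)O1 (boron groups of 7 and 8); potassium peroxymonosulfate, [K+].[O-]S(=O)(=O)OO (the new oxygen of 9)
Why: Sterically governed iridium-catalysed C–H borylation (Hartwig–Miyaura type) of the phenol masked in situ as its boryl ether occurs at the only C–H without an ortho substituent (para to the methyl), and peroxymonosulfate oxidation of the C–B bond gives the phenol.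

**Step 5**
Reactants: 9 5-methoxy-4-methylbenzene-1,3-diol
Product: 10 [(5-methoxy-4-methyl-1,3-phenylene)bis(oxy)]bis[tri(propan-2-yl)silane]
Conditions: TIPSCl (2.4 equiv), imidazole, DMF, 40 °C
Reagents that add atoms: chlorotri(propan-2-yl)silane (TIPSCl), CC(C)[Si](Cl)(C(C)C)C(C)C
Why: Standard imidazole-promoted silyl ether formation on both phenols, giving bulky groups that steer the next step and survive strong base.

**Step 6**
Reactants: 10 [(5-methoxy-4-methyl-1,3-phenylene)bis(oxy)]bis[tri(propan-2-yl)silane]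
Product: 11 [(4-bromo-5-methoxy-6-methyl-1,3-phenylene)bis(oxy)]bis[tri(propan-2-yl)silane]
Conditions: NBS (1.0 equiv), MeCN, −20 to 0 °C
Reagents that add atoms: N-bromosuccinimide, O=C1CCC(=O)N1Br
Why: Electrophilic aromatic bromination of a tri-oxygenated arene; the C–H between the two silyloxy groups is shielded (the silyl group next to the methyl is forced towards it), so bromine enters at the C–H flanked by the methoxy group.

**Step 7**
Reactants: 5 1-[(2S)-5-methoxy-7-(methoxymethoxy)-2-phenyl-3,4-dihydro-2H-chromen-8-yl]ethanone; 11 [(4-bromo-5-methoxy-6-methyl-1,3-phenylene)bis(oxy)]bis[tri(propan-2-yl)silane]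
Product: 15 (2S)-8-(6-hydroxy-4-methoxy-5-methyl-1-benzofuran-2-yl)-5-methoxy-2-phenyl-3,4-dihydro-2H-chromen-7-ol, via silylated aryl benzyl ketone 12 (not isolated), via dihydroxy ketone 13 (not isolated), via MOM-protected benzofuran 14 (not isolated)
Conditions: Pd(OAc)2 (5 mol%), P(t-Bu)3·HBF4 (10 mol%), NaOtBu (2.5 equiv), toluene, 80 °C; then Bu4NF, THF, rt; then HCl, MeOH, 50 °C
Reagents that add atoms: none
Why: Buchwald–Hartwig-type ketone α-arylation at the only enolisable position, then fluoride desilylation and acid-catalysed cyclodehydration (C–O bond; only the ring B hydroxyl ortho to the CH2 can reach the carbonyl) with MOM cleavage in methanol; the C2 stereocentre is untouched by base, fluoride or dilute acid.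

**Compound list**
1 | 1-(2,6-dihydroxy-4-methoxyphenyl)ethanone | CC(=O)c1c(O)cc(OC)cc1O | starting material
2 | (E)-3-phenylprop-2-en-1-ol | OC/C=C/c1ccccc1 | starting material
3 | 1-{2,6-dihydroxy-4-methoxy-3-[(2E)-3-phenylprop-2-en-1-yl]phenyl}ethanone | CC(=O)c1c(O)cc(OC)c(C/C=C/c2ccccc2)c1O | intermediate
4 | 1-[(2S)-7-hydroxy-5-methoxy-2-phenyl-3,4-dihydro-2H-chromen-8-yl]ethanone | COc1cc(O)c(C(C)=O)c2c1CC[C@@H](c1ccccc1)O2 | intermediate
5 | 1-[(2S)-5-methoxy-7-(methoxymethoxy)-2-phenyl-3,4-dihydro-2H-chromen-8-yl]ethanone | COc1cc(OCOC)c(C(C)=O)c2c1CC[C@@H](c1ccccc1)O2 | intermediate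
6 | 3-methoxy-2-methylphenol | COc1cccc(O)c1C | starting material
7 | 2-(3-methoxy-2-methylphenoxy)-4,4,5,5-tetramethyl-1,3,2-dioxaborolane | COc1cccc(OB2OC(C)(C)C(C)(C)O2)c1C | intermediate
8 | 2-{3-methoxy-4-methyl-5-[(4,4,5,5-tetramethyl-1,3,2-dioxaborolan-2-yl)oxy]phenyl}-4,4,5,5-tetramethyl-1,3,2-dioxaborolane | COc1cc(B2OC(C)(C)C(C)(C)O2)cc(OB3OC(C)(C)C(C)(C)O3)c1C | intermediate
9 | 5-methoxy-4-methylbenzene-1,3-diol | COc1cc(O)cc(O)c1C | intermediate
10 | [(5-methoxy-4-methyl-1,3-phenylene)bis(oxy)]bis[tri(propan-2-yl)silane] | COc1cc(O[Si](C(C)C)(C(C)C)C(C)C)cc(O[Si](C(C)C)(C(C)C)C(C)C)c1C | intermediate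
11 | [(4-bromo-5-methoxy-6-methyl-1,3-phenylene)bis(oxy)]bis[tri(propan-2-yl)silane] | COc1c(Br)c(O[Si](C(C)C)(C(C)C)C(C)C)cc(O[Si](C(C)C)(C(C)C)C(C)C)c1C | intermediate
12 | 1-[(2S)-5-methoxy-7-(methoxymethoxy)-2-phenyl-3,4-dihydro-2H-chromen-8-yl]-2-{2-methoxy-3-methyl-4,6-bis[tri(propan-2-yl)silyloxy]phenyl}ethanone | COc1cc(OCOC)c(C(=O)Cc3c(OC)c(C)c(O[Si](C(C)C)(C(C)C)C(C)C)cc3O[Si](C(C)C)(C(C)C)C(C)C)c2c1CC[C@@H](c1ccccc1)O2 | intermediate
13 | 2-(4,6-dihydroxy-2-methoxy-3-methylphenyl)-1-[(2S)-5-methoxy-7-(methoxymethoxy)-2-phenyl-3,4-dihydro-2H-chromen-8-yl]ethanone | COc1cc(OCOC)c(C(=O)Cc3c(OC)c(C)c(O)cc3O)c2c1CC[C@@H](c1ccccc1)O2 | intermediate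
14 | 4-methoxy-2-[(2S)-5-methoxy-7-(methoxymethoxy)-2-phenyl-3,4-dihydro-2H-chromen-8-yl]-5-methyl-1-benzofuran-6-ol | COc1cc(OCOC)c(-c2cc3c(OC)c(C)c(O)cc3o2)c2c1CC[C@@H](c1ccccc1)O2 | intermediate
15 | (2S)-8-(6-hydroxy-4-methoxy-5-methyl-1-benzofuran-2-yl)-5-methoxy-2-phenyl-3,4-dihydro-2H-chromen-7-ol | COc1cc(O)c(-c2cc3c(OC)c(C)c(O)cc3o2)c2c1CC[C@@H](c1ccccc1)O2 | target

**Totals**
Total steps: 7. Longest linear sequence: 4 steps (1 → 3 → 4 → 5 → 15, or 6 → 9 → 10 → 11 → 15).

**Steps most likely to fail**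

Step 2 (proposed new method). Turnover with two free phenols and an N–F oxidant, and enantioselectivity at a benzylic centre that can leak through a free cation, are unproven. The fallback uses known chemistry, sets out from 1 and comes back at 4. Sc(OTf)3-catalysed conjugate C-alkylation of 1 with phenyl vinyl ketone (MeCN, rt) gives 1-[2,6-dihydroxy-4-methoxy-3-(3-oxo-3-phenylpropyl)phenyl]ethanone F1. Noyori-type asymmetric transfer hydrogenation with RuCl[(R,R)-TsDPEN](p-cymene) and HCO2H/Et3N reduces only the unhindered phenyl ketone to 1-{2,6-dihydroxy-3-[(3R)-3-hydroxy-3-phenylpropyl]-4-methoxyphenyl}ethanone F2. Mitsunobu ring closure (PPh3, DIAD, THF, 0 °C) by the neighbouring phenol with inversion gives 4.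

Step 6. Regioselectivity rests on sterics alone; bromination between the two silyloxy groups would give a useless isomer. The fallback sets out from 10 and comes back at 11. Directed ortho-lithiation (s-BuLi, TMEDA, THF, −78 °C), in which the methoxy group is the only coordinating director, gives {2-methoxy-3-methyl-4,6-bis[tri(propan-2-yl)silyloxy]phenyl}lithium F3, which is quenched with BrCH2CH2Br to give 11.

Step 7. Oxidative addition and C–C coupling at an electron-rich aryl bromide flanked by a methoxy and a bulky silyloxy group may be slow, and the three-stage one-pot must go cleanly. The fallback replaces enolate arylation by an alkyne route, sets out from 5 and comes back at 14.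
- Ketone 5 with LiN(i-Pr)2 and ClP(O)(OEt)2 (THF, −78 °C) gives diethyl 1-[(2S)-5-methoxy-7-(methoxymethoxy)-2-phenyl-3,4-dihydro-2H-chromen-8-yl]ethenyl phosphate F4.
- More LiN(i-Pr)2 eliminates F4 to (2S)-8-ethynyl-5-methoxy-7-(methoxymethoxy)-2-phenyl-3,4-dihydro-2H-chromene F5.
- Copper-free Sonogashira coupling of F5 with 11 (PdCl2(MeCN)2, XPhos, Cs2CO3, MeCN, 80 °C) gives (2S)-5-methoxy-7-(methoxymethoxy)-8-({2-methoxy-3-methyl-4,6-bis[tri(propan-2-yl)silyloxy]phenyl}ethynyl)-2-phenyl-3,4-dihydro-2H-chromene F6.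
- Bu4NF (THF, 60 °C) desilylates F6 to 4-{[(2S)-5-methoxy-7-(methoxymethoxy)-2-phenyl-3,4-dihydro-2H-chromen-8-yl]ethynyl}-5-methoxy-6-methylbenzene-1,3-diol F7, whose ortho phenoxide adds 5-endo-dig to the alkyne to give 14.
- HCl/MeOH, as in the last stage of step 7, then gives 15.

**Further compounds**
F1 | step 2 | 1-[2,6-dihydroxy-4-methoxy-3-(3-oxo-3-phenylpropyl)phenyl]ethanone | CC(=O)c1c(O)cc(OC)c(CCC(=O)c2ccccc2)c1O
F2 | step 2 | 1-{2,6-dihydroxy-3-[(3R)-3-hydroxy-3-phenylpropyl]-4-methoxyphenyl}ethanone | CC(=O)c1c(O)cc(OC)c(CC[C@@H](O)c2ccccc2)c1O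
F3 | step 6 | {2-methoxy-3-methyl-4,6-bis[tri(propan-2-yl)silyloxy]phenyl}lithium | [Li]c1c(OC)c(C)c(O[Si](C(C)C)(C(C)C)C(C)C)cc1O[Si](C(C)C)(C(C)C)C(C)C
F4 | step 7 | diethyl 1-[(2S)-5-methoxy-7-(methoxymethoxy)-2-phenyl-3,4-dihydro-2H-chromen-8-yl]ethenyl phosphate | COc1cc(OCOC)c(C(=C)OP(=O)(OCC)OCC)c2c1CC[C@@H](c1ccccc1)O2
F5 | step 7 | (2S)-8-ethynyl-5-methoxy-7-(methoxymethoxy)-2-phenyl-3,4-dihydro-2H-chromene | COc1cc(OCOC)c(C#C)c2c1CC[C@@H](c1ccccc1)O2
F6 | step 7 | (2S)-5-methoxy-7-(methoxymethoxy)-8-({2-methoxy-3-methyl-4,6-bis[tri(propan-2-yl)silyloxy]phenyl}ethynyl)-2-phenyl-3,4-dihydro-2H-chromene | COc1cc(OCOC)c(C#Cc3c(OC)c(C)c(O[Si](C(C)C)(C(C)C)C(C)C)cc3O[Si](C(C)C)(C(C)C)C(C)C)c2c1CC[C@@H](c1ccccc1)O2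
F7 | step 7 | 4-{[(2S)-5-methoxy-7-(methoxymethoxy)-2-phenyl-3,4-dihydro-2H-chromen-8-yl]ethynyl}-5-methoxy-6-methylbenzene-1,3-diol | COc1cc(OCOC)c(C#Cc3c(OC)c(C)c(O)cc3O)c2c1CC[C@@H](c1ccccc1)O2
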